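**Plan**
1. Ring numbering of the dienone half: C1 carbonyl, C2 methyl-bearing, C3 enol, C4 quaternary, C5 enol, C6 bridge-bearing. The retrosynthesis first cuts the two C–C bonds of the bridging CH2 (to the arene and to C6), then the ring bond C3–C4.
2. Enabling feature: the carbocycle C1–C6 is a cyclic 1,3,5-tricarbonyl array whose C4 carries a fourth (isobutyryl) carbonyl. C3 is therefore an acyl carbon and C4 the central carbon of a 1,3-diketone, so C3–C4 is a Claisen bond. The same chain is stable as a ring isomer, a 4-hydroxy-2-pyranone in which C3 is the lactone carbonyl on the C5 enol oxygen.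
3. Forward order: pyranone 1 is acylated and prenylated at its 6-methyl carbon (the future C4), then the pyranone is isomerised to the carbocycle by C3–C4 closure. The arene half (Friedel–Crafts acylation, C-prenylation, Mannich base) is joined last through an o-quinone methide, which forms the CH2 bridge.
4. Stereochemistry: the only stereocentre, quaternary C4, arises in the ring closure from a planar enolate (both epimers of the precursor converge) on a chiral bis(oxazoline)–magnesium template. No later step touches it.

Key step: step 3

Assumption: the sense of induction of the bis(oxazoline)–magnesium template in step 3 cannot be fixed by analogy; the two ligand enantiomers are equally available, and one calibration run settles the choice.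

**Step 1**
Reactants: 1 4-hydroxy-3,6-dimethyl-2H-pyran-2-one; 2 N-methoxy-N,2-dimethylpropanamide
Product: 3 4-hydroxy-3-methyl-6-(3-methyl-2-oxobutyl)-2H-pyran-2-one
Conditions: LiN(i-Pr)2 (2.3 equiv), THF, −78 °C; 2 (1.1 equiv), −78 to 0 °C; 1 M HCl
Reagents that add atoms: N-methoxy-N,2-dimethylpropanamide (2), CC(C)C(=O)N(C)OC
Why: Double deprotonation (4-OH, then the 6-methyl group, vinylogous to the lactone carbonyl) should give a dianion that is C-acylated at the exocyclic carbon; the N-methoxy-N-methylamide holds the tetrahedral chelate until work-up, so the more acidic ketone cannot quench the dianion (dianion acylation of a hydroxypyranone, Weinreb ketone synthesis).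

**Step 2**
Reactants: 3 4-hydroxy-3-methyl-6-(3-methyl-2-oxobutyl)-2H-pyran-2-one; 4 1-bromo-3-methylbut-2-ene
Product: 5 rac-6-(2,7-dimethyl-3-oxooct-6-en-4-yl)-4-hydroxy-3-methyl-2H-pyran-2-one
Conditions: LiN(SiMe3)2 (2.1 equiv), THF, −78 to 0 °C; 4 (1.0 equiv), 0 °C; 1 M HCl
Reagents that add atoms: 1-bromo-3-methylbut-2-ene (4), CC(C)=CCBr
Why: The second equivalent of base forms the ketone enolate at the CH2 between pyranone C6 and the isobutyryl carbonyl, by far the most nucleophilic site of the dianion, and the soft allylic bromide should alkylate it at carbon (SN2 alkylation of a dianion); the aromatic pyranone keeps its C3 and C5 out of play, and the new C–H stereocentre may be racemic because step 3 erases it.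

**Step 3**
Reactants: 5 rac-6-(2,7-dimethyl-3-oxooct-6-en-4-yl)-4-hydroxy-3-methyl-2H-pyran-2-one
Product: 7 (4R)-3,5-dihydroxy-2-methyl-4-(2-methylpropanoyl)-4-(3-methylbut-2-en-1-yl)cyclohexa-2,5-dien-1-one, via ring-opened methyl trioxo ester 6 (not isolated)
Conditions: Mg(OMe)2 (1.5 equiv), 2,2'-(propane-2,2-diyl)bis(4-phenyl-4,5-dihydrooxazole) (1.6 equiv, enantiomer chosen for the (4R)-dienone), THF, 45 °C; then cold 1 M HCl
Reagents that add atoms: none
Why: Proposed new method: Mg-bound methoxide adds to the lactone carbonyl of 5 and opens the pyranone to the trioxo ester 6, held as a magnesium polyenolate in which both epimers of 5 have become one planar enolate at chain C6; this carbon attacks the C1 ester carbonyl and methoxide leaves again, so methanol is only a shuttle and the isomerisation is pulled by the stabilised trione enolate of 7. The closest known reaction types are the Mg(OMe)2-mediated Claisen cyclisation of 6-(2-oxoalkyl)-4-hydroxy-2-pyranones and 3,5,7-trioxo esters to acylphloroglucinols, and enantioselective additions of bis(oxazoline)-bound magnesium enolates of 2-substituted 1,3-dicarbonyl compounds to external electrophiles; a tethered ester as electrophile and an acyl-bearing quaternary carbon as product are new. The carbocycle closes 6-exo-trig (enolate carbon C6 onto the exocyclic C=O of the C1 ester). The quaternary centre is set by the C2-symmetric ligand on the magnesium that chelates the C5 and C7 oxygens: its two phenyl groups block, on opposite faces, the space above one or the other carbonyl end of the planar diketonate, so the tether that starts at the C5 end can arch only over the face whose C5-side quadrant is empty, and the ester meets one enantiotopic face of C6. The step needs C- over O-acylation and Claisen over aldol closure: magnesium ties up both diketonate oxygens and any pyranone re-formed by O-attack re-enters the cycle, while the only other electrophile is the hindered isopropyl ketone, whose aldol adduct cannot dehydrate and therefore reverts.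

**Step 4**
Reactants: 8 benzene-1,3,5-triol; 9 2-methylpropanoyl chloride
Product: 10 2-methyl-1-(2,4,6-trihydroxyphenyl)propan-1-one
Conditions: AlCl3 (3.5 equiv), PhNO2, 65 °C; then ice, 1 M HCl
Reagents that add atoms: 2-methylpropanoyl chloride (9), CC(C)C(Cl)=O
Why: Friedel–Crafts C-acylation of the electron-rich triol; the AlCl3-complexed aryl ketone is deactivated, so a single acyl group should enter.

**Step 5**
Reactants: 10 2-methyl-1-(2,4,6-trihydroxyphenyl)propan-1-one; 4 1-bromo-3-methylbut-2-ene
Product: 11 2-methyl-1-[2,4,6-trihydroxy-3-(3-methylbut-2-en-1-yl)phenyl]propan-1-one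
Conditions: 4 (1.0 equiv), 10% aq. KOH, 0 °C
Reagents that add atoms: 1-bromo-3-methylbut-2-ene (4), CC(C)=CCBr
Why: C-alkylation of the acylphloroglucinol phenolate by the soft allylic bromide in water, where hydrogen-bonded phenolate oxygens favour attack through carbon; the two free ring positions are equivalent, so one mono-prenyl isomer should form, and one equivalent of bromide limits over-alkylation.

**Step 6**
Reactants: 11 2-methyl-1-[2,4,6-trihydroxy-3-(3-methylbut-2-en-1-yl)phenyl]propan-1-one
Product: 12 1-[3-[(dimethylamino)methyl]-2,4,6-trihydroxy-5-(3-methylbut-2-en-1-yl)phenyl]-2-methylpropan-1-one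
Conditions: 37% aq. CH2O (1.1 equiv), 40% aq. Me2NH (1.2 equiv), EtOH, 0 °C to rt
Reagents that add atoms: formaldehyde, C=O; dimethylamine, CNC
Why: Mannich reaction at the only unsubstituted ring carbon, which is activated by two ortho hydroxyl groups; with no free ring position left the Mannich base cannot self-couple.

**Step 7**
Reactants: 7 (4R)-3,5-dihydroxy-2-methyl-4-(2-methylpropanoyl)-4-(3-methylbut-2-en-1-yl)cyclohexa-2,5-dien-1-one; 12 1-[3-[(dimethylamino)methyl]-2,4,6-trihydroxy-5-(3-methylbut-2-en-1-yl)phenyl]-2-methylpropan-1-one
Product: 14 (4S)-3,5-dihydroxy-2-methyl-4-(2-methylpropanoyl)-4-(3-methylbut-2-en-1-yl)-6-{[2,4,6-trihydroxy-3-(2-methylpropanoyl)-5-(3-methylbut-2-en-1-yl)phenyl]methyl}cyclohexa-2,5-dien-1-one, via o-quinone methide 13 (not isolated)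
Conditions: toluene, 90 °C, N2 stream
Reagents that add atoms: none
Why: The acidic enol 7 protonates the benzylic amine, thermal loss of Me2NH should give o-quinone methide 13, and the enolate of 7 adds through its only unsubstituted ring carbon C6 (Michael addition to an o-quinone methide, the Mannich-base route to methylene-bridged phloroglucinols); rearomatisation fixes the C-adduct while O-adducts revert. The quaternary centre is not involved; its descriptor changes from R to S only because the sequence-rule ranking of its two ring neighbours changes once C6 carries carbon.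

**Compound list**
1 | 4-hydroxy-3,6-dimethyl-2H-pyran-2-one | CC1=CC(O)=C(C)C(=O)O1 | starting material
2 | N-methoxy-N,2-dimethylpropanamide | CC(C)C(=O)N(C)OC | starting material
3 | 4-hydroxy-3-methyl-6-(3-methyl-2-oxobutyl)-2H-pyran-2-one | CC(C)C(=O)CC1=CC(O)=C(C)C(=O)O1 | intermediate
4 | 1-bromo-3-methylbut-2-ene (prenyl bromide) | CC(C)=CCBr | starting material
5 | rac-6-(2,7-dimethyl-3-oxooct-6-en-4-yl)-4-hydroxy-3-methyl-2H-pyran-2-one | CC(C)C(=O)C(CC=C(C)C)C1=CC(O)=C(C)C(=O)O1 | intermediate
6 | methyl 2,8-dimethyl-6-(3-methylbut-2-en-1-yl)-3,5,7-trioxononanoate (present as its magnesium polyenolate, not isolated) | COC(=O)C(C)C(=O)CC(=O)C(CC=C(C)C)C(=O)C(C)C | intermediate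
7 | (4R)-3,5-dihydroxy-2-methyl-4-(2-methylpropanoyl)-4-(3-methylbut-2-en-1-yl)cyclohexa-2,5-dien-1-one | O=C1C=C(O)[C@@](CC=C(C)C)(C(=O)C(C)C)C(O)=C1C | intermediate
8 | benzene-1,3,5-triol | Oc1cc(O)cc(O)c1 | starting material
9 | 2-methylpropanoyl chloride | CC(C)C(Cl)=O | starting material
10 | 2-methyl-1-(2,4,6-trihydroxyphenyl)propan-1-one | CC(C)C(=O)c1c(O)cc(O)cc1O | intermediate
11 | 2-methyl-1-[2,4,6-trihydroxy-3-(3-methylbut-2-en-1-yl)phenyl]propan-1-one | CC(C)=CCc1c(O)cc(O)c(C(=O)C(C)C)c1O | intermediate
12 | 1-[3-[(dimethylamino)methyl]-2,4,6-trihydroxy-5-(3-methylbut-2-en-1-yl)phenyl]-2-methylpropan-1-one | CC(C)=CCc1c(O)c(CN(C)C)c(O)c(C(=O)C(C)C)c1O | intermediate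
13 | o-quinone methide from 12: 3,5-dihydroxy-6-methylidene-2-(2-methylpropanoyl)-4-(3-methylbut-2-en-1-yl)cyclohexa-2,4-dien-1-one (not isolated) | C=C1C(=O)C(C(=O)C(C)C)=C(O)C(CC=C(C)C)=C1O | intermediate
14 | (4S)-3,5-dihydroxy-2-methyl-4-(2-methylpropanoyl)-4-(3-methylbut-2-en-1-yl)-6-{[2,4,6-trihydroxy-3-(2-methylpropanoyl)-5-(3-methylbut-2-en-1-yl)phenyl]methyl}cyclohexa-2,5-dien-1-one | CC(C)=CCc1c(O)c(CC2=C(O)[C@@](CC=C(C)C)(C(=O)C(C)C)C(O)=C(C)C2=O)c(O)c(C(=O)C(C)C)c1O | target

**Count**
Total step count: 7. Longest linear sequence: 4 steps (steps 1, 2, 3, 7; the arene branch, steps 4, 5, 6, 7, is equally long).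

**Steps most likely to fail**

Step 3 (proposed new method). The ring closure may run through ligand-free magnesium aggregates and give poor facial selectivity. Pyranone opening may be slow in THF. Methoxide may also cleave the isobutyryl group from the product by retro-Claisen reaction with aromatisation. The fallback sets out from 5 and uses only known chemistry. Compound 5 is isomerised with Mg(OMe)2 in boiling methanol without ligand, the established pyranone-to-acylphloroglucinol Claisen cyclisation, to give the racemic cyclohexadienone F1. This strong vinylogous acid is resolved by fractional crystallisation of its 1-phenylethylammonium salt F2 (enantiopure amine is used, chosen so that the salt of 7 crystallises). Acidification with cold dilute HCl comes back to the route at 7.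

Step 2. Alkylation may go to the enolate oxygen or the 4-oxido group, or the active methylene may be alkylated twice. The fallback sets out from 1 and reverses the order of the two bond formations. The dianion of 1 (LiN(i-Pr)2, THF) is alkylated with 4 at the 6-methyl carbon to give 4-hydroxy-3-methyl-6-(4-methylpent-3-en-1-yl)-2H-pyran-2-one F3. A second dianion, now at the CH2 next to the pyranone ring, is acylated with 2, so the prenyl-bearing carbon is formed by C-acylation of a carbanion that can react only once. This comes back to the route at 5.

Step 7. The o-quinone methide may oligomerise before it is trapped, C–C bond formation may be slow relative to reversible O-alkylation, and the liberated amine may induce retro-Claisen loss of the isobutyryl group at C4. The fallback sets out from 7 (with 11 from step 5) and reverses the polarity of the union. Compound 7 is converted with CH2O and Me2NH into its Mannich base, (4S)-6-[(dimethylamino)methyl]-3,5-dihydroxy-2-methyl-4-(2-methylpropanoyl)-4-(3-methylbut-2-en-1-yl)cyclohexa-2,5-dien-1-one F4. Warming F4 with 11 in toluene releases Me2NH and should give the 6-methylidene cyclohexenetrione F5 (not isolated). The free ring position of 11 traps F5 in a Friedel–Crafts-type conjugate addition, which comes back to the route at 14.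

**Further compounds**
F1 | step 3 | racemic 3,5-dihydroxy-2-methyl-4-(2-methylpropanoyl)-4-(3-methylbut-2-en-1-yl)cyclohexa-2,5-dien-1-one | O=C1C=C(O)C(CC=C(C)C)(C(=O)C(C)C)C(O)=C1C
F2 | step 3 | 1-phenylethylammonium salt of 7 (amine stereocentre left unspecified in the SMILES) | CC([NH3+])c1ccccc1.O=C1C=C([O-])[C@@](CC=C(C)C)(C(=O)C(C)C)C(O)=C1C
F3 | step 2 | 4-hydroxy-3-methyl-6-(4-methylpent-3-en-1-yl)-2H-pyran-2-one | CC(C)=CCCC1=CC(O)=C(C)C(=O)O1
F4 | step 7 | (4S)-6-[(dimethylamino)methyl]-3,5-dihydroxy-2-methyl-4-(2-methylpropanoyl)-4-(3-methylbut-2-en-1-yl)cyclohexa-2,5-dien-1-one | CN(C)CC1=C(O)[C@@](CC=C(C)C)(C(=O)C(C)C)C(O)=C(C)C1=O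
F5 | step 7 | 6-methylidene cyclohexenetrione from F4, configuration at C4 unchanged (not isolated) | C=C1C(=O)[C@@](CC=C(C)C)(C(=O)C(C)C)C(O)=C(C)C1=O
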